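Suppose a one-step world: starting material passes to product at one rate, and two chemists argue over which concentration sets its order.

the same everywhere: starting material 0.038 M

| run | partner | temperature | remark | time |
|---|---|---|---|---|
| summer | 0.037 M | 68 °C | run made earlier |  |
| dusk | 0.059 M | 84 °C | run made earlier |  |
| gamma | 0.0266 M | 80 °C |  | 4.0 min |
| zeta | 0.0266 M | 70 °C |  | 4.0 min |

summer run (percent of the starting material charged)

| time / min | intermediate B / % | starting material / % | intermediate A / % | product / % |
|---|---|---|---|---|
| 0.333 | 0.3 | 96.2 | 2.7 | 1.0 |
| 1.00 | 0.4 | 88.5 | 6.9 | 2.6 |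
| 2.00 | 3.0 | 78.1 | 10.9 | 6.0 |
| 3.00 | 4.0 | 69.3 | 14.1 | 11.5 |
| 4.00 | 6.0 | 62.9 | 16.0 | 16.2 |

dusk run (percent of the starting material charged)

| time / s | intermediate B / % | starting material / % | intermediate A / % | product / % |
|---|---|---|---|---|
| 25.0 | 1.4 | 77.8 | 13.4 | 6.4 |
| 50.0 | 4.4 | 60.5 | 16.9 | 16.3 |
| 80.0 | 8.2 | 44.5 | 17.4 | 28.1 |
| 90.0 | 9.6 | 40.2 | 16.7 | 31.4 |
| 120 | 11.2 | 31.5 | 15.1 | 39.5 |

(scatter of a reading: 0.5 percentage points)

- which of these there is most of at the end, counted by the starting material in it, gamma (intermediate A / intermediate B / product / starting material)
- which of these there is most of at the end, counted by the starting material in it, zeta (intermediate A / intermediate B / product / starting material)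
- amount of the one of these that there is most of at the end, in percent of the starting material charged, gamma
- amount of the one of these that there is most of at the end, in percent of the starting material charged, zeta



The first chemist leaves partner out of the rate. The last summer reading gives 0.116 min⁻¹ and the last dusk reading 0.578 min⁻¹, and this number, the natural log of charged over left divided by time, is her loss constant. The first dusk reading gives 0.602 min⁻¹, close to the last. From the two temperatures she takes 102 kJ mol⁻¹. That carries the constant to 0.392 min⁻¹ in gamma and 0.143 min⁻¹ in zeta, leaving 20.9% and 56.5% of the starting material.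

The second chemist answers that the dusk run had more partner as well as more heat. For him the constant is pseudo-first-order, proportional to partner. Dividing by partner, and repeating the reckoning at the smaller charge, he leaves 45.3% in gamma and 67.9% in zeta, so in his one-step world he bets on product in gamma, at 54.7%, and on starting material in zeta.

I side with her. At the first summer reading, intermediate B, the form I take to hold partner, stands at 0.3%, less than the 3.80% of starting material already gone.

The forecast takes her side: “this step appears zero order in partner”. It says product at 44% in gamma and starting material at 55% in zeta, the latter lower than my 56.5%.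

The simulation gives product at 56.3% in gamma and starting material at 56.0% in zeta. Gamma's product is 12 percentage points above the forecast, and its intermediate A, about 23 there, stands at 14.4%.

    starting material ⇌ intermediate A (K = 4.90, k = 0.00200 s⁻¹, Ea = 103 kJ mol⁻¹, ΔH = −3.00 kJ mol⁻¹)
    intermediate A → product (k = 0.00410 s⁻¹, Ea = 92.0 kJ mol⁻¹)
    partner + intermediate A ⇌ intermediate B (K = 35.0 M⁻¹, k = 0.0900 M⁻¹ s⁻¹, Ea = 55.0 kJ mol⁻¹, ΔH = −39.0 kJ mol⁻¹)
    starting material → product (k = 4.90 × 10⁻⁴ s⁻¹, Ea = 104 kJ mol⁻¹)
    intermediate B → decomposed reagent (k = 3.60 × 10⁻⁴ s⁻¹, Ea = 110 kJ mol⁻¹)
    (constants at 70 °C)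

Gamma holds 21.2% of starting material, against her 20.9% and his 45.3%. Moving partner by itself from the summer run to gamma's charge gives 62.4%, while moving temperature by itself gives 21.1%. His view has its region in the step from intermediate A to intermediate B, where partner does stand in the rate. For the repeat of gamma at 55 °C, her constant becomes 0.0280 min⁻¹, which leaves 89.4%. That flask holds 89.3% of starting material.

The earlier runs and the new flask are simulated on assumed constants; noise was put on by code.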